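**Retrosynthetic overview**

1. Side-chain atoms are called C1' (carbinol CH), C2' (CH2), C3' (vinylic CH) and C4' (alkene carbon bearing CH2OH). The C3'–C2' bond is cut to give a (Z)-alkenyl iodide (decalin plus Z-iodomethylene allylic alcohol) and (4R)-4-[(2S)-oxiranyl]-γ-butyrolactone. Both carbons are electrophiles and are joined in the last step by a nickel-catalysed reductive cross-electrophile coupling, with no protecting group.
2. Enabling feature: the hydroxyl on C1' sits next to C2', so O, C1' and C2' can be carried as a terminal oxirane ring whose CH2 is the electrophile and whose opening reveals the carbinol. The hydroxymethyl on C4' is cis to C3', so iodine can be placed on C3' through a five-membered O–Mg–C3' chelate ring.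
3. Alkenyl iodide: (+)-sclareolide supplies rings A and B with C5 and C10. Acid-equilibrated lactone opening sets the C8=C9 alkene, and the two-carbon arm becomes a Grignard reagent that adds across propargyl alcohol (anti-carbomagnesiation, then iodinolysis).
4. Epoxy lactone: (S)-5-(hydroxymethyl)furan-2(5H)-one undergoes trans radical hydroxymethylation at C4, then a base-triggered lactone transposition closes the target's γ-lactone ring and the oxirane in one operation.
5. Ring order: decalin (chiral pool), then γ-butyrolactone and temporary oxirane (step 7), then the oxirane is opened in the key step, which closes no ring.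

Key step: step 8

Remark on the chemistry: the decalin of the target (4aS,8aS) has the configuration of (+)-sclareolide, the carbinol and the lactone carbon are both (R), the alkene is (Z), and both hydroxyl groups are carried free through the last step.

**Route**

Step 1
Reactants: 1 (+)-sclareolide
Product: 2 methyl 2-[(4aS,8aS)-2,5,5,8a-tetramethyl-3,4,4a,5,6,7,8,8a-octahydronaphthalen-1-yl]acetate
Conditions: conc. H2SO4, MeOH, 65 °C
Reagents that add atoms: methanol, CO
Why: Acid ionises the tertiary C8–O bond of the lactone (E1 elimination combined with Fischer esterification) and, under equilibrating protic acid, proton loss should settle on the tetrasubstituted C8=C9 alkene; the C9 stereocenter is erased on purpose, C5 and C10 are untouched, and minor trisubstituted or exocyclic isomers would be removed on AgNO3-impregnated silica.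

Step 2
Reactants: 2 methyl 2-[(4aS,8aS)-2,5,5,8a-tetramethyl-3,4,4a,5,6,7,8,8a-octahydronaphthalen-1-yl]acetate
Product: 3 2-[(4aS,8aS)-2,5,5,8a-tetramethyl-3,4,4a,5,6,7,8,8a-octahydronaphthalen-1-yl]ethan-1-ol
Conditions: LiAlH4, THF, 0 °C to rt; Fieser work-up
Reagents that add atoms: none
Why: Hydride reduction of an ester to the primary alcohol, to which the isolated tetrasubstituted alkene is inert.

Step 3
Reactants: 3 2-[(4aS,8aS)-2,5,5,8a-tetramethyl-3,4,4a,5,6,7,8,8a-octahydronaphthalen-1-yl]ethan-1-ol
Product: 4 (4aS,8aS)-1-(2-bromoethyl)-2,5,5,8a-tetramethyl-3,4,4a,5,6,7,8,8a-octahydronaphthalene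
Conditions: CBr4, PPh3, CH2Cl2, 0 °C
Reagents that add atoms: carbon tetrabromide, BrC(Br)(Br)Br
Why: Appel bromination of a primary alcohol by SN2 displacement of the oxyphosphonium group under neutral conditions that leave the alkene alone.

Step 4
Reactants: 4 (4aS,8aS)-1-(2-bromoethyl)-2,5,5,8a-tetramethyl-3,4,4a,5,6,7,8,8a-octahydronaphthalene; 5 prop-2-yn-1-ol
Product: 9 (2Z)-3-iodo-2-{2-[(4aS,8aS)-2,5,5,8a-tetramethyl-3,4,4a,5,6,7,8,8a-octahydronaphthalen-1-yl]ethyl}prop-2-en-1-ol, via homoallylic Grignard reagent 6 (not isolated), via bromomagnesium propargyl alkoxide 7 (not isolated), via cyclic alkenylmagnesium alkoxide 8 (not isolated)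
Conditions: 4, Mg turnings, THF, 50 °C; separately 5, EtMgBr (1.0 equiv), THF, 0 °C (1.5 equiv of 7); Grignard solution into the alkoxide, CuI (10 mol%), THF, 0 °C to rt; then I2, −20 °C to rt; aq. NH4Cl/Na2S2O3
Reagents that add atoms: iodine, II
Why: Copper-catalysed anti-carbomagnesiation of a propargylic magnesium alkoxide delivers the alkyl group to C2 and magnesium to C3 on the side of the CH2O group, and iodinolysis of the resulting five-membered O–Mg–C chelate ring with retention should fix iodine cis to CH2OH, which is the Z geometry of the target alkene.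

Step 5
Reactants: 10 (5S)-5-(hydroxymethyl)furan-2(5H)-one
Product: 11 [(2S)-5-oxo-2,5-dihydrofuran-2-yl]methyl 4-methylbenzenesulfonate
Conditions: TsCl, pyridine, CH2Cl2, 0 °C
Reagents that add atoms: p-toluenesulfonyl chloride, Cc1ccc(cc1)S(Cl)(=O)=O
Why: O-sulfonylation of the primary alcohol, with pyridine too weak a base to deprotonate the γ-position, so the C5 stereocenter should not racemise.

Step 6
Reactants: 11 [(2S)-5-oxo-2,5-dihydrofuran-2-yl]methyl 4-methylbenzenesulfonate
Product: 12 [(2S,3R)-3-(hydroxymethyl)-5-oxooxolan-2-yl]methyl 4-methylbenzenesulfonate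
Conditions: degassed MeOH (solvent), benzophenone (0.2 equiv), hν 350 nm (Pyrex), rt
Reagents that add atoms: methanol, CO
Why: Benzophenone-sensitised radical conjugate addition (Giese type): the hydroxymethyl radical formed by hydrogen abstraction from methanol adds to C4 of the butenolide on the face anti to the C5 substituent, which sets the new (R) center trans to it, and the tosylate does not absorb at 350 nm.

Step 7
Reactants: 12 [(2S,3R)-3-(hydroxymethyl)-5-oxooxolan-2-yl]methyl 4-methylbenzenesulfonate
Product: 14 (4R)-4-[(2S)-oxiran-2-yl]oxolan-2-one, via transposed hydroxy tosylate lactone 13 (not isolated)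
Conditions: DBU (1.2 equiv), CH2Cl2, 0 °C to rt
Reagents that add atoms: none
Why: Base-mediated acyl transfer (5-exo-trig attack of the primary hydroxyl on the lactone carbonyl; direct displacement of the tosylate would need a trans-fused bicyclo[3.3.0] ring) frees the secondary oxygen, which closes the oxirane by intramolecular Williamson displacement (3-exo-tet) and so pulls the lactone equilibrium forward, with both stereocenters untouched.

Step 8
Reactants: 9 (2Z)-3-iodo-2-{2-[(4aS,8aS)-2,5,5,8a-tetramethyl-3,4,4a,5,6,7,8,8a-octahydronaphthalen-1-yl]ethyl}prop-2-en-1-ol; 14 (4R)-4-[(2S)-oxiran-2-yl]oxolan-2-one (1.5 equiv)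
Product: 16 (4R)-4-[(1R,3Z)-1-hydroxy-4-(hydroxymethyl)-6-[(4aS,8aS)-2,5,5,8a-tetramethyl-3,4,4a,5,6,7,8,8a-octahydronaphthalen-1-yl]hex-3-en-1-yl]oxolan-2-one, via iodohydrin 15 (not isolated)
Conditions: NiCl2(dme) (10 mol%), 2,2'-bipyridine (10 mol%), NaI (25 mol%), Et3N·HCl (1.0 equiv), Mn powder (2.0 equiv), DMPU, 25 °C
Reagents that add atoms: none
Why: Two electrophilic carbons are united: iodide, helped by Et3N·HCl, opens oxirane 14 by SN2 at its CH2 to give iodohydrin 15, zerovalent nickel–bipyridine inserts into the C–I bond of 9 with retention, the primary β-hydroxyalkyl radical released from 15 by halogen abstraction at monovalent nickel is captured by the divalent (Z)-alkenylnickel iodide, the resulting trivalent alkenyl(alkyl)nickel reductively eliminates the C(sp2)–C(sp3) bond, and Mn returns nickel to its low-valent state. The closest known reaction type is the nickel-catalysed reductive cross-electrophile coupling of aryl and vinyl halides with terminal epoxides under iodide co-catalysis. No ring is closed; the oxirane ring is opened. No new stereocenter is made: the carbinol center is the untouched (S)-oxirane carbon (its descriptor becomes R only through the change in CIP ranking), the lactone center is remote from the radical site, and the Z geometry is carried over from 9. The step needs opening at CH2 and not CH (iodide attacks the unhindered terminus), cross- over homo-coupling (the sp2 iodide reacts by oxidative addition, the sp3 iodide by radical formation), and retention of alkene geometry (reductive elimination from trivalent nickel should outrun alkenyl isomerisation). It also needs chemoselectivity, which the buffered medium secures because no carbanion or free alkoxide is formed, so the γ-lactone, the free allylic alcohol and the new secondary alcohol (which could otherwise transpose the lactone) are left alone.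

**Compound list**

1 | (+)-sclareolide, (3aR,5aS,9aS,9bR)-3a,6,6,9a-tetramethyldecahydronaphtho[2,1-b]furan-2(1H)-one | CC1(CCC[C@]2([C@H]1CC[C@@]3([C@@H]2CC(=O)O3)C)C)C | starting material
2 | methyl 2-[(4aS,8aS)-2,5,5,8a-tetramethyl-3,4,4a,5,6,7,8,8a-octahydronaphthalen-1-yl]acetate | CC1=C(CC(=O)OC)[C@@]2(C)CCCC(C)(C)[C@@H]2CC1 | intermediate
3 | 2-[(4aS,8aS)-2,5,5,8a-tetramethyl-3,4,4a,5,6,7,8,8a-octahydronaphthalen-1-yl]ethan-1-ol | CC1=C(CCO)[C@@]2(C)CCCC(C)(C)[C@@H]2CC1 | intermediate
4 | (4aS,8aS)-1-(2-bromoethyl)-2,5,5,8a-tetramethyl-3,4,4a,5,6,7,8,8a-octahydronaphthalene | CC1=C(CCBr)[C@@]2(C)CCCC(C)(C)[C@@H]2CC1 | intermediate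
5 | prop-2-yn-1-ol (propargyl alcohol) | C#CCO | starting material
6 | {2-[(4aS,8aS)-2,5,5,8a-tetramethyl-3,4,4a,5,6,7,8,8a-octahydronaphthalen-1-yl]ethyl}magnesium bromide | CC1=C(CC[Mg]Br)[C@@]2(C)CCCC(C)(C)[C@@H]2CC1 | intermediate (not isolated)
7 | bromomagnesium prop-2-yn-1-olate | C#CCO[Mg]Br | intermediate (not isolated)
8 | 4-{2-[(4aS,8aS)-2,5,5,8a-tetramethyl-3,4,4a,5,6,7,8,8a-octahydronaphthalen-1-yl]ethyl}-2,5-dihydro-1,2-oxamagnesole (five-membered O–Mg–C=C–CH2 ring) | CC1=C(CCC3=C[Mg]OC3)[C@@]2(C)CCCC(C)(C)[C@@H]2CC1 | intermediate (not isolated)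
9 | (2Z)-3-iodo-2-{2-[(4aS,8aS)-2,5,5,8a-tetramethyl-3,4,4a,5,6,7,8,8a-octahydronaphthalen-1-yl]ethyl}prop-2-en-1-ol | CC1=C(CC/C(=C/I)CO)[C@@]2(C)CCCC(C)(C)[C@@H]2CC1 | intermediate
10 | (5S)-5-(hydroxymethyl)furan-2(5H)-one | O=C1C=C[C@@H](CO)O1 | starting material
11 | [(2S)-5-oxo-2,5-dihydrofuran-2-yl]methyl 4-methylbenzenesulfonate | O=C1C=C[C@@H](COS(=O)(=O)c2ccc(C)cc2)O1 | intermediate
12 | [(2S,3R)-3-(hydroxymethyl)-5-oxooxolan-2-yl]methyl 4-methylbenzenesulfonate (trans) | OC[C@H]1CC(=O)O[C@@H]1COS(=O)(=O)c1ccc(C)cc1 | intermediate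
13 | (2S)-2-hydroxy-2-[(3R)-5-oxooxolan-3-yl]ethyl 4-methylbenzenesulfonate | Cc1ccc(cc1)S(=O)(=O)OC[C@@H](O)[C@H]1COC(=O)C1 | intermediate (not isolated)
14 | (4R)-4-[(2S)-oxiran-2-yl]oxolan-2-one | O=C1C[C@H](CO1)[C@H]2CO2 | intermediate
15 | (4R)-4-[(1S)-1-hydroxy-2-iodoethyl]oxolan-2-one | IC[C@@H](O)[C@H]1COC(=O)C1 | intermediate (not isolated)
16 | (4R)-4-[(1R,3Z)-1-hydroxy-4-(hydroxymethyl)-6-[(4aS,8aS)-2,5,5,8a-tetramethyl-3,4,4a,5,6,7,8,8a-octahydronaphthalen-1-yl]hex-3-en-1-yl]oxolan-2-one (CNP0164639.2) | CC1=C(CC/C(=C/C[C@@H](O)[C@H]2COC(=O)C2)CO)[C@@]2(C)CCCC(C)(C)[C@@H]2CC1 | target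

**Count**

Total steps: 8. Longest linear sequence: 5 steps (steps 1, 2, 3, 4 and 8); the epoxy lactone branch is steps 5, 6 and 7.

**Steps most likely to fail**

1. Step 8. The alkene geometry may erode at the alkenylnickel stage, and reductive homocoupling or protodeiodination of the alkenyl iodide may outrun capture of the β-hydroxyalkyl radical. The fallback replaces the reductive union by a polar nucleophile–electrophile opening. It sets out from 9. Silylation (TBSCl, imidazole, CH2Cl2) should give the tert-butyldimethylsilyl ether F1. Iodine–magnesium exchange (i-PrMgCl·LiCl, THF, 0 °C) should give the (Z)-alkenylmagnesium chloride F2 with retention. CuI-catalysed (10 mol%) SN2 opening of oxirane 14 at its CH2 at −40 °C, quenched cold with aqueous NH4Cl so that the magnesium alkoxide cannot transpose the lactone, should give the silyl-protected coupling product F3. HF·pyridine in THF at 0 °C then removes the silyl group, and the route is rejoined at 16.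

2. Step 7. The acyl-transfer relay may stall at the lactone equilibrium, or intermolecular transesterification (oligomer formation) may overtake the intramolecular relay. The fallback separates the two events and sets out from 12. K2CO3 in MeOH at 0 °C lets methoxide open the lactone, and the freed secondary alkoxide closes the oxirane, which should give methyl (3R)-4-hydroxy-3-[(2S)-oxiran-2-yl]butanoate F4. PPTS in CH2Cl2, where no alkoxide is present, then closes the γ-lactone through the primary hydroxyl, and the route is rejoined at 14.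

3. Step 6. Hydrogen abstraction from methanol and the radical chain may be inefficient, so that photoreduction or telomerisation of the butenolide, or slow photodegradation of the sulfonate, takes over. The fallback uses an organocopper hydroxymethyl-anion equivalent instead of a radical and sets out from 11. Copper-catalysed conjugate addition of (isopropoxydimethylsilyl)methylmagnesium chloride (CuBr·SMe2 10 mol%, THF, −78 °C), anti to the C5 substituent, should give the [(2S,3S)-3-(silylmethyl)] lactone tosylate F5. Tamao–Fleming oxidation (H2O2, KF, KHCO3, THF/MeOH, 0 °C to rt) converts C–Si into C–OH, and the route is rejoined at 12.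

**Further compounds**

F1 | step 8 | tert-butyl({(2Z)-3-iodo-2-[2-((4aS,8aS)-2,5,5,8a-tetramethyl-3,4,4a,5,6,7,8,8a-octahydronaphthalen-1-yl)ethyl]prop-2-en-1-yl}oxy)dimethylsilane | CC1=C(CC/C(=C/I)CO[Si](C)(C)C(C)(C)C)[C@@]2(C)CCCC(C)(C)[C@@H]2CC1
F2 | step 8 | {(1Z)-3-[(tert-butyldimethylsilyl)oxy]-2-[2-((4aS,8aS)-2,5,5,8a-tetramethyl-3,4,4a,5,6,7,8,8a-octahydronaphthalen-1-yl)ethyl]prop-1-en-1-yl}magnesium chloride | CC1=C(CC/C(=C/[Mg]Cl)CO[Si](C)(C)C(C)(C)C)[C@@]2(C)CCCC(C)(C)[C@@H]2CC1
F3 | step 8 | (4R)-4-[(1R,3Z)-4-({[tert-butyl(dimethyl)silyl]oxy}methyl)-1-hydroxy-6-[(4aS,8aS)-2,5,5,8a-tetramethyl-3,4,4a,5,6,7,8,8a-octahydronaphthalen-1-yl]hex-3-en-1-yl]oxolan-2-one | CC1=C(CC/C(=C/C[C@@H](O)[C@H]2COC(=O)C2)CO[Si](C)(C)C(C)(C)C)[C@@]2(C)CCCC(C)(C)[C@@H]2CC1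
F4 | step 7 | methyl (3R)-4-hydroxy-3-[(2S)-oxiran-2-yl]butanoate | COC(=O)C[C@H](CO)[C@H]1CO1
F5 | step 6 | [(2S,3S)-3-{[dimethyl(propan-2-yloxy)silyl]methyl}-5-oxooxolan-2-yl]methyl 4-methylbenzenesulfonate | CC(C)O[Si](C)(C)C[C@H]1CC(=O)O[C@@H]1COS(=O)(=O)c1ccc(C)cc1
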